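**Neighbour first.** A neighbouring run with the binding of starting material made one-way is held for the end; this flask keeps that step reversible. Free enzyme binds starting material to the first complex, which sheds first product and leaves loaded enzyme. Loaded enzyme binds second substrate, fed from the held gas, to the second complex, which releases target and free enzyme.

starting material 0.15 M; gas 13 mM (held); free enzyme 0.073 mol%

1. the form that holds most of the catalyst when 10% of the starting material are converted (second complex / loaded enzyme / first complex / free enzyme)
2. its share of the catalyst then

**What counts.** The second complex loses second substrate at 5.32 s⁻¹, far faster than it releases target at 0.0410 s⁻¹, so its equilibrium constant 46.6 L mol⁻¹ outweighs its rate constant. The first complex likewise reverts at 0.119 s⁻¹ against 0.0140 s⁻¹ forward, so 4.9 L mol⁻¹ outweighs 0.581 L mol⁻¹ s⁻¹. Up to 10% conversion, decomposition, 1.26 × 10⁻⁶ s⁻¹, can be dropped beside transfer, 6.87 × 10⁻⁵ s⁻¹. The rate constants of the two chemical steps and the gas data must be known well.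

**Binding ratio.** In a steady cycle, the first complex forms as fast as it leaves, and dividing these rates removes time. So c(first complex)/c(free enzyme) equals c(starting material) times the binding constant 4.38 L mol⁻¹, the forward constant over the sum of the back and chemical constants. At 10% conversion, that ratio is 0.592. Equal flow through both complexes puts the second complex at 0.202 per free enzyme.

**Own reckoning.** Loaded enzyme remains the rival. It would equal free enzyme at c(second substrate) = 4.37 mM, where free enzyme would hold 35.8%. There, gas supplies 5.93 × 10⁻⁷ M s⁻¹ against a demand of 3.25 × 10⁻⁷ M s⁻¹, so by this estimate c(second substrate) climbs past that level, on a transfer time of 4.04 h. This reckoning names free enzyme, between 35.8% and 55.8%, and goes no further.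

**Forecast.** It gives free enzyme at 41%, from 37% to 45%, finding the first half-cycle “comparable to the gas supply limit”.

**Result.** The simulation gives free enzyme at 41.5%, as the forecast said: a resting state that leaves 58.5% of the catalyst in the other three forms, with loaded enzyme at 25.5%.

    starting material + free enzyme ⇌ first complex (K1 = 4.9 L mol⁻¹, k1 = 0.581 L mol⁻¹ s⁻¹)
    first complex → loaded enzyme + first product (k2 = 0.0140 s⁻¹)
    second substrate + loaded enzyme ⇌ second complex (K3 = 46.6 L mol⁻¹, k3 = 248 L mol⁻¹ s⁻¹)
    second complex → free enzyme + target (k4 = 0.0410 s⁻¹)
    second substrate → decomposed reagent (k5 = 1.26 × 10⁻⁶ s⁻¹)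
    gas ⇌ second substrate, rate k6*(csat - [second substrate]) (k6 = 6.87 × 10⁻⁵ s⁻¹, csat = 13 mM)

**Back run.** The readings of first complex over free enzyme give 0.592, against the binding ratio of 0.592. After 1.20 d, the binding constant gives 0.495 and the readings 0.495. The back run of binding raises the apparent order in free enzyme at 10% conversion from 0.60 to 0.83. With that back run taken away, the rate there is 1.38 times the actual one.

Its constants are invented, and the outcome is calculated.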